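**Plan**

1. Cuts, in retrosynthetic order: the four Si–O bonds; the side-chain bond C1'–C2' (carbinol to dienyl), giving epoxy aldehyde 11 and (1E,3Z)-dienyl iodide 25; the oxirane oxygen O7 and the aldehyde level, giving diene diol 7; then ring bonds C1–C2 and C4–C5 (7-oxabicyclo[4.1.0]heptene numbering of the target), giving two molecules of (Z)-iodoenal 5.
2. Enabling feature: with O7 taken back to a C1=C6 alkene and the carbinol carbon C1' levelled with the hydroxymethyl carbon, ring carbons C1–C6 form a cis-2,5-disubstituted cyclohexa-2,5-diene-1,4-diol with a C2 axis. Its two halves are the same unit C(CH2O)=CH–CH(OH), joined head to tail.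
3. Forward, core: 5 (3 steps); cyclodimerization builds the carbocycle; silylation; removal of either homotopic primary silyl group; directed epoxidation closes the oxirane; oxidation gives 11.
4. Forward, ring A and union: epoxy-olefin cyclization of (R)-6,7-epoxygeranyl acetate makes ring A; its arm is grown by Takai iodo-olefination, Negishi coupling with a (Z)-bromopropenyl boronate and iodination to 25; 11 and 25 are joined by a chromium-mediated coupling and desilylated.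
5. Stereochemistry: C2 and C5 from the chiral chromium catalyst in the dimerization; C1 and C6 from attack anti to both silyloxy groups; C1' from the chiral chromium catalyst in the fragment coupling; the ring A carbinol from Shi epoxidation and its neighbour from the chair cyclization; the E alkene from the Takai reaction, the Z alkene from syn-bromoboration of propyne.

Key step: step 4

Abbreviations: TBS = tert-butyl(dimethyl)silyl; Bpin = 4,4,5,5-tetramethyl-1,3,2-dioxaborolan-2-yl; PMB = 4-methoxybenzyl; L* = chiral 2-(4-isopropyl-4,5-dihydrooxazol-2-yl)aryl methanesulfonamide ligand.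

Remark: in steps 4 and 18 the antipode of L* that gives the S carbinol is to be fixed in a small trial run; the sense of induction is not asserted here.

**Step 1**
Reactants: 1 but-2-yne-1,4-diol
Product: 2 4-(TBSO)but-2-yn-1-ol
Conditions: NaH (1 equiv), THF, 0 °C; TBSCl (1 equiv), rt
Reagents that add atoms: tert-butyl(chloro)dimethylsilane, CC(C)(C)[Si](C)(C)Cl
Why: Monosilylation of a symmetric diol through its monosodium alkoxide (McDougal protocol) should cap one hydroxyl only.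

**Step 2**
Reactants: 2 4-(TBSO)but-2-yn-1-ol
Product: 4 (2Z)-4-(TBSO)-3-iodobut-2-en-1-ol, via cyclic alkenylalanate 3 (not isolated)
Conditions: NaAlH2(OCH2CH2OCH3)2, THF, 0 °C; EtOAc; I2, −78 °C to 0 °C; aq. Na2S2O3
Reagents that add atoms: iodine, II
Why: Hydroxyl-directed trans-hydroalumination of the propargylic alcohol places aluminium on the distal alkyne carbon in the five-membered alanate 3, and iodinolysis with retention should give the (Z)-3-iodo allylic alcohol, with iodine cis to CH2OH.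

**Step 3**
Reactants: 4 (2Z)-4-(TBSO)-3-iodobut-2-en-1-ol
Product: 5 (2Z)-4-(TBSO)-3-iodobut-2-enal
Conditions: MnO2, CH2Cl2, rt, dark; used at once
Reagents that add atoms: none
Why: Allylic oxidation with MnO2 is neutral and should keep the Z geometry that places iodide and aldehyde on the same side of the alkene.

**Step 4**
Reactants: 5 (2Z)-4-(TBSO)-3-iodobut-2-enal (two molecules)
Product: 7 (1S,4S)-2,5-bis[(TBSO)methyl]cyclohexa-2,5-diene-1,4-diol, via acyclic iodoaldehyde dimer 6 (not isolated)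
Conditions: CrCl2 (10 mol %), L* (11 mol %), 1,8-bis(dimethylamino)naphthalene (11 mol %), NiCl2(2,9-dimethyl-1,10-phenanthroline) (1 mol %), Mn powder, Zr(C5H5)2Cl2, MeCN, rt, slow addition of 5; aq. NaHCO3 work-up
Reagents that add atoms: none
Why: Proposed new method: zerovalent nickel inserts into the C–I bond of 5, the alkenyl group passes to trivalent chromium bearing L*, and this alkenylchromium adds 1,2 to the aldehyde of a second molecule of 5 to give dimer 6, whose own iodide enters the same cycle and closes onto its cis-disposed aldehyde, while Zr(C5H5)2Cl2 releases the chromium alkoxide and Mn returns chromium to the divalent state. The closest known reactions are the catalytic asymmetric Nozaki–Hiyama–Kishi coupling of alkenyl iodides with aldehydes and its intramolecular six-ring variant; new is their use as a head-to-tail cyclodimerization of a (Z)-3-iodoenal. The ring closes in a 6-exo-trig mode, the two Z alkenes of 6 holding the alkenylchromium carbon and the aldehyde within bonding distance. Both carbinol centers (C1 and C4 of 7) are set by L* on chromium; because the same face selection acts twice on the same kind of aldehyde, the homochiral, C2-symmetric cis-diol is favoured, and mismatched events are diverted to the separable meso trans-diol. The step needs ring closure to outrun chain growth, and needs the first alkoxide not to add to the cis aldehyde (lactol, then furan). The preorganized Z,Z skipped diene, the low stationary concentration of 5 and capping of the alkoxide by zirconium should secure both.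

**Step 5**
Reactants: 7 (1S,4S)-2,5-bis[(TBSO)methyl]cyclohexa-2,5-diene-1,4-diol
Product: 8 (3S,6S)-3,6-bis(TBSO)-1,4-bis[(TBSO)methyl]cyclohexa-1,4-diene
Conditions: TBSOTf, 2,6-lutidine, CH2Cl2, −78 °C
Reagents that add atoms: tert-butyldimethylsilyl trifluoromethanesulfonate, CC(C)(C)[Si](C)(C)OS(=O)(=O)C(F)(F)F
Why: Silyl triflate silylation under basic conditions caps both doubly allylic alcohols before they can dehydrate to an arene, and the two silyloxy groups later shield the top face of the ring.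

**Step 6**
Reactants: 8 (3S,6S)-3,6-bis(TBSO)-1,4-bis[(TBSO)methyl]cyclohexa-1,4-diene
Product: 9 [(3S,6S)-3,6-bis(TBSO)-4-[(TBSO)methyl]cyclohexa-1,4-dien-1-yl]methanol
Conditions: HF·pyridine, pyridine, THF, 0 °C, stopped at partial conversion; recovered 8 recycled
Reagents that add atoms: none
Why: Selective desilylation: primary allylic silyl ethers are cleaved faster than secondary ones by buffered HF, and since the two primary ethers of C2-symmetric 8 are homotopic, loss of either gives the same alcohol 9.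

**Step 7**
Reactants: 9 [(3S,6S)-3,6-bis(TBSO)-4-[(TBSO)methyl]cyclohexa-1,4-dien-1-yl]methanol
Product: 10 [(1S,2S,5R,6S)-2,5-bis(TBSO)-4-[(TBSO)methyl]-7-oxabicyclo[4.1.0]hept-3-en-1-yl]methanol
Conditions: VO(acac)2 (cat.), t-BuOOH, CH2Cl2, 0 °C
Reagents that add atoms: tert-butyl hydroperoxide, CC(C)(C)OO
Why: Vanadium-catalysed hydroxyl-directed epoxidation (Sharpless–Michaelson type) should oxidize only the alkene that carries the free allylic alcohol, and the oxygen is delivered to the face anti to both silyloxy groups, which sets C1 and C6.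

**Step 8**
Reactants: 10 [(1S,2S,5R,6S)-2,5-bis(TBSO)-4-[(TBSO)methyl]-7-oxabicyclo[4.1.0]hept-3-en-1-yl]methanol
Product: 11 (1S,2S,5R,6S)-2,5-bis(TBSO)-4-[(TBSO)methyl]-7-oxabicyclo[4.1.0]hept-3-ene-1-carbaldehyde
Conditions: Dess–Martin periodinane, NaHCO3, CH2Cl2, 0 °C to rt
Reagents that add atoms: none
Why: Dess–Martin oxidation under buffered conditions should give the epoxy aldehyde, whose quaternary alpha carbon cannot epimerize.

**Step 9**
Reactants: 12 geranyl acetate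
Product: 13 (2E)-5-[(2R)-3,3-dimethyloxiran-2-yl]-3-methylpent-2-en-1-yl acetate
Conditions: D-fructose-derived Shi ketone (30 mol %), KHSO5 (as 2KHSO5·KHSO4·K2SO4), K2CO3, Bu4NHSO4, MeCN/CH2(OMe)2/aq. borate buffer, 0 °C
Reagents that add atoms: potassium peroxymonosulfate, [K+].[O-]S(=O)(=O)OO
Why: Shi asymmetric epoxidation: the chiral dioxirane attacks the electron-rich 6,7-alkene (the 2,3-alkene is deactivated by the allylic acetate) through the spiro transition state that should give the R epoxide.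

**Step 10**
Reactants: 13 (2E)-5-[(2R)-3,3-dimethyloxiran-2-yl]-3-methylpent-2-en-1-yl acetate
Product: 14 [(1S,5R)-5-hydroxy-2,6,6-trimethylcyclohex-2-en-1-yl]methyl acetate
Conditions: ZrCl4, CH2Cl2, −20 °C to rt
Reagents that add atoms: none
Why: Lewis-acid-promoted epoxy-olefin cyclization through a chair transition state: the E alkene opens the epoxide at its tertiary carbon, the carbinol keeps the epoxide configuration, the new center C1 carries CH2OAc cis (diequatorial) to the hydroxyl, and proton loss should give mainly the endocyclic alkene.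

**Step 11**
Reactants: 14 [(1S,5R)-5-hydroxy-2,6,6-trimethylcyclohex-2-en-1-yl]methyl acetate
Product: 15 [(1S,5R)-5-(TBSO)-2,6,6-trimethylcyclohex-2-en-1-yl]methyl acetate
Conditions: TBSOTf, 2,6-lutidine, CH2Cl2, 0 °C
Reagents that add atoms: tert-butyldimethylsilyl trifluoromethanesulfonate, CC(C)(C)[Si](C)(C)OS(=O)(=O)C(F)(F)F
Why: Silyl triflate silylation should protect the hindered secondary alcohol next to the gem-dimethyl carbon.

**Step 12**
Reactants: 15 [(1S,5R)-5-(TBSO)-2,6,6-trimethylcyclohex-2-en-1-yl]methyl acetate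
Product: 16 [(1S,5R)-5-(TBSO)-2,6,6-trimethylcyclohex-2-en-1-yl]methanol
Conditions: K2CO3 (cat.), MeOH, rt
Reagents that add atoms: none
Why: Base-catalysed transesterification removes the acetate and leaves the silyl ether.

**Step 13**
Reactants: 16 [(1S,5R)-5-(TBSO)-2,6,6-trimethylcyclohex-2-en-1-yl]methanol
Product: 17 (1S,5R)-5-(TBSO)-2,6,6-trimethylcyclohex-2-ene-1-carbaldehyde
Conditions: Dess–Martin periodinane, NaHCO3, CH2Cl2, 0 °C; crude used at once
Reagents that add atoms: none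
Why: Buffered Dess–Martin oxidation is neutral, so the epimerizable beta,gamma-unsaturated aldehyde should neither epimerize nor move its alkene into conjugation.

**Step 14**
Reactants: 17 (1S,5R)-5-(TBSO)-2,6,6-trimethylcyclohex-2-ene-1-carbaldehyde
Product: 18 tert-butyl({(1R,5S)-5-[(E)-2-iodoethenyl]-4,6,6-trimethylcyclohex-3-en-1-yl}oxy)dimethylsilane
Conditions: CHI3, CrCl2, THF/dioxane, 0 °C to rt
Reagents that add atoms: iodoform, IC(I)I
Why: Takai iodo-olefination with the geminal dichromium reagent from CHI3 is E-selective and non-basic, so the sensitive aldehyde should survive.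

**Step 15**
Reactants: 19 propyne
Product: 21 2-[(1Z)-2-bromoprop-1-en-1-yl]-4,4,5,5-tetramethyl-1,3,2-dioxaborolane, via dibromo[(1Z)-2-bromoprop-1-enyl]borane 20 (not isolated)
Conditions: BBr3, CH2Cl2, −78 °C to rt; pinacol, −78 °C to rt
Reagents that add atoms: boron tribromide, BrB(Br)Br; pinacol, CC(C)(O)C(C)(C)O
Why: Syn-bromoboration of propyne places bromine on the internal carbon cis to boron, and exchange with pinacol gives the stable (Z)-bromoalkenyl boronate.

**Step 16**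
Reactants: 18 tert-butyl({(1R,5S)-5-[(E)-2-iodoethenyl]-4,6,6-trimethylcyclohex-3-en-1-yl}oxy)dimethylsilane; 21 2-[(1Z)-2-bromoprop-1-en-1-yl]-4,4,5,5-tetramethyl-1,3,2-dioxaborolane
Product: 24 tert-butyldimethyl({(1R,5S)-4,6,6-trimethyl-5-[(1E,3Z)-3-methyl-4-(Bpin)buta-1,3-dien-1-yl]cyclohex-3-en-1-yl}oxy)silane, via alkenyllithium 22 (not isolated), via alkenylzinc bromide 23 (not isolated)
Conditions: t-BuLi (2 equiv), Et2O, −78 °C; ZnBr2, THF, −78 °C to 0 °C; 21, Pd[P(t-Bu)3]2 (2 mol %), THF, rt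
Reagents that add atoms: none
Why: Iodine–lithium exchange, transmetalation to zinc and Negishi coupling at the C–Br bond of 21 all proceed with retention and leave the pinacol boronate untouched, so the (1E,3Z)-dienyl boronate should result.

**Step 17**
Reactants: 24 tert-butyldimethyl({(1R,5S)-4,6,6-trimethyl-5-[(1E,3Z)-3-methyl-4-(Bpin)buta-1,3-dien-1-yl]cyclohex-3-en-1-yl}oxy)silane
Product: 25 tert-butyl({(1R,5S)-5-[(1E,3Z)-4-iodo-3-methylbuta-1,3-dien-1-yl]-4,6,6-trimethylcyclohex-3-en-1-yl}oxy)dimethylsilane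
Conditions: aq. NaOH, THF, 0 °C; I2, dark
Reagents that add atoms: iodine, II
Why: Base-mediated iododeboronation of an alkenyl boronate proceeds with retention and should give the (Z)-alkenyl iodide.

**Step 18**
Reactants: 11 (1S,2S,5R,6S)-2,5-bis(TBSO)-4-[(TBSO)methyl]-7-oxabicyclo[4.1.0]hept-3-ene-1-carbaldehyde; 25 tert-butyl({(1R,5S)-5-[(1E,3Z)-4-iodo-3-methylbuta-1,3-dien-1-yl]-4,6,6-trimethylcyclohex-3-en-1-yl}oxy)dimethylsilane
Product: 26 (1S,2Z,4E)-1-[(1S,2S,5R,6S)-2,5-bis(TBSO)-4-[(TBSO)methyl]-7-oxabicyclo[4.1.0]hept-3-en-1-yl]-3-methyl-5-[(1S,5R)-5-(TBSO)-2,6,6-trimethylcyclohex-2-en-1-yl]penta-2,4-dien-1-ol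
Conditions: CrCl2 (20 mol %), L* (22 mol %), 1,8-bis(dimethylamino)naphthalene (22 mol %), NiCl2(2,9-dimethyl-1,10-phenanthroline) (2 mol %), Mn powder, Zr(C5H5)2Cl2, MeCN, rt
Reagents that add atoms: none
Why: Catalytic asymmetric Nozaki–Hiyama–Kishi coupling: the alkenylchromium from 25 keeps its Z geometry and adds to the aldehyde of 11, and L* on chromium is relied on to select the aldehyde face that gives the 1S carbinol (new center C1'), against the Felkin–Anh preference of the epoxy aldehyde.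

**Step 19**
Reactants: 26 (1S,2Z,4E)-1-[(1S,2S,5R,6S)-2,5-bis(TBSO)-4-[(TBSO)methyl]-7-oxabicyclo[4.1.0]hept-3-en-1-yl]-3-methyl-5-[(1S,5R)-5-(TBSO)-2,6,6-trimethylcyclohex-2-en-1-yl]penta-2,4-dien-1-ol
Product: 27 (1R,2S,5R,6S)-1-[(1S,2Z,4E)-1-hydroxy-5-[(1S,5R)-5-hydroxy-2,6,6-trimethylcyclohex-2-en-1-yl]-3-methylpenta-2,4-dien-1-yl]-4-(hydroxymethyl)-7-oxabicyclo[4.1.0]hept-3-ene-2,5-diol
Conditions: HF·pyridine, excess pyridine, THF, 0 °C to rt
Reagents that add atoms: none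
Why: Buffered fluoride desilylation should cleave all four silyl ethers without opening the epoxide or ionizing the dienyl carbinol, and gives the target.

**Compound list**

1 | but-2-yne-1,4-diol | OCC#CCO | starting material
2 | 4-(TBSO)but-2-yn-1-ol | OCC#CCO[Si](C)(C)C(C)(C)C | intermediate
3 | sodium 3-[(TBSO)methyl]-2,2-bis(2-methoxyethoxy)-2,5-dihydro-1,2-oxaaluminol-2-uide | [Na+].COCCO[Al-]1(OCCOC)OCC=C1CO[Si](C)(C)C(C)(C)C | intermediate
4 | (2Z)-4-(TBSO)-3-iodobut-2-en-1-ol | OC/C=C(\I)CO[Si](C)(C)C(C)(C)C | intermediate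
5 | (2Z)-4-(TBSO)-3-iodobut-2-enal | O=C/C=C(\I)CO[Si](C)(C)C(C)(C)C | intermediate
6 | (2Z,4S,5Z)-7-(TBSO)-3-[(TBSO)methyl]-4-hydroxy-6-iodohepta-2,5-dienal (drawn as the free alcohol; present as its zirconium alkoxide) | O=C/C=C(/CO[Si](C)(C)C(C)(C)C)[C@@H](O)/C=C(\I)CO[Si](C)(C)C(C)(C)C | intermediate
7 | (1S,4S)-2,5-bis[(TBSO)methyl]cyclohexa-2,5-diene-1,4-diol | CC(C)(C)[Si](C)(C)OCC1=C[C@H](O)C(CO[Si](C)(C)C(C)(C)C)=C[C@@H]1O | intermediate
8 | (3S,6S)-3,6-bis(TBSO)-1,4-bis[(TBSO)methyl]cyclohexa-1,4-diene | CC(C)(C)[Si](C)(C)OCC1=C[C@H](O[Si](C)(C)C(C)(C)C)C(CO[Si](C)(C)C(C)(C)C)=C[C@@H]1O[Si](C)(C)C(C)(C)C | intermediate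
9 | [(3S,6S)-3,6-bis(TBSO)-4-[(TBSO)methyl]cyclohexa-1,4-dien-1-yl]methanol | OCC1=C[C@H](O[Si](C)(C)C(C)(C)C)C(CO[Si](C)(C)C(C)(C)C)=C[C@@H]1O[Si](C)(C)C(C)(C)C | intermediate
10 | [(1S,2S,5R,6S)-2,5-bis(TBSO)-4-[(TBSO)methyl]-7-oxabicyclo[4.1.0]hept-3-en-1-yl]methanol | OC[C@]12O[C@H]1[C@H](O[Si](C)(C)C(C)(C)C)C(CO[Si](C)(C)C(C)(C)C)=C[C@@H]2O[Si](C)(C)C(C)(C)C | intermediate
11 | (1S,2S,5R,6S)-2,5-bis(TBSO)-4-[(TBSO)methyl]-7-oxabicyclo[4.1.0]hept-3-ene-1-carbaldehyde | O=C[C@]12O[C@H]1[C@H](O[Si](C)(C)C(C)(C)C)C(CO[Si](C)(C)C(C)(C)C)=C[C@@H]2O[Si](C)(C)C(C)(C)C | intermediate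
12 | geranyl acetate, (2E)-3,7-dimethylocta-2,6-dien-1-yl acetate | CC(=O)OC/C=C(\C)CCC=C(C)C | starting material
13 | (2E)-5-[(2R)-3,3-dimethyloxiran-2-yl]-3-methylpent-2-en-1-yl acetate | CC(=O)OC/C=C(\C)CC[C@H]1OC1(C)C | intermediate
14 | [(1S,5R)-5-hydroxy-2,6,6-trimethylcyclohex-2-en-1-yl]methyl acetate | CC1=CC[C@@H](O)C(C)(C)[C@H]1COC(C)=O | intermediate
15 | [(1S,5R)-5-(TBSO)-2,6,6-trimethylcyclohex-2-en-1-yl]methyl acetate | CC1=CC[C@@H](O[Si](C)(C)C(C)(C)C)C(C)(C)[C@H]1COC(C)=O | intermediate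
16 | [(1S,5R)-5-(TBSO)-2,6,6-trimethylcyclohex-2-en-1-yl]methanol | CC1=CC[C@@H](O[Si](C)(C)C(C)(C)C)C(C)(C)[C@H]1CO | intermediate
17 | (1S,5R)-5-(TBSO)-2,6,6-trimethylcyclohex-2-ene-1-carbaldehyde | CC1=CC[C@@H](O[Si](C)(C)C(C)(C)C)C(C)(C)[C@H]1C=O | intermediate
18 | tert-butyl({(1R,5S)-5-[(E)-2-iodoethenyl]-4,6,6-trimethylcyclohex-3-en-1-yl}oxy)dimethylsilane | CC1=CC[C@@H](O[Si](C)(C)C(C)(C)C)C(C)(C)[C@H]1/C=C/I | intermediate
19 | propyne | CC#C | starting material
20 | dibromo[(1Z)-2-bromoprop-1-en-1-yl]borane | C/C(Br)=C/B(Br)Br | intermediate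
21 | 2-[(1Z)-2-bromoprop-1-en-1-yl]-4,4,5,5-tetramethyl-1,3,2-dioxaborolane | C/C(Br)=C/B1OC(C)(C)C(C)(C)O1 | intermediate
22 | {(E)-2-[(1S,5R)-5-(TBSO)-2,6,6-trimethylcyclohex-2-en-1-yl]ethenyl}lithium | CC1=CC[C@@H](O[Si](C)(C)C(C)(C)C)C(C)(C)[C@H]1/C=C/[Li] | intermediate
23 | bromo{(E)-2-[(1S,5R)-5-(TBSO)-2,6,6-trimethylcyclohex-2-en-1-yl]ethenyl}zinc | CC1=CC[C@@H](O[Si](C)(C)C(C)(C)C)C(C)(C)[C@H]1/C=C/[Zn]Br | intermediate
24 | tert-butyldimethyl({(1R,5S)-4,6,6-trimethyl-5-[(1E,3Z)-3-methyl-4-(Bpin)buta-1,3-dien-1-yl]cyclohex-3-en-1-yl}oxy)silane | CC1=CC[C@@H](O[Si](C)(C)C(C)(C)C)C(C)(C)[C@H]1/C=C/C(C)=C\B1OC(C)(C)C(C)(C)O1 | intermediate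
25 | tert-butyl({(1R,5S)-5-[(1E,3Z)-4-iodo-3-methylbuta-1,3-dien-1-yl]-4,6,6-trimethylcyclohex-3-en-1-yl}oxy)dimethylsilane | CC1=CC[C@@H](O[Si](C)(C)C(C)(C)C)C(C)(C)[C@H]1/C=C/C(C)=C\I | intermediate
26 | (1S,2Z,4E)-1-[(1S,2S,5R,6S)-2,5-bis(TBSO)-4-[(TBSO)methyl]-7-oxabicyclo[4.1.0]hept-3-en-1-yl]-3-methyl-5-[(1S,5R)-5-(TBSO)-2,6,6-trimethylcyclohex-2-en-1-yl]penta-2,4-dien-1-ol | CC1=CC[C@@H](O[Si](C)(C)C(C)(C)C)C(C)(C)[C@H]1/C=C/C(C)=C\[C@H](O)[C@]12O[C@H]1[C@H](O[Si](C)(C)C(C)(C)C)C(CO[Si](C)(C)C(C)(C)C)=C[C@@H]2O[Si](C)(C)C(C)(C)C | intermediate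
27 | (1R,2S,5R,6S)-1-[(1S,2Z,4E)-1-hydroxy-5-[(1S,5R)-5-hydroxy-2,6,6-trimethylcyclohex-2-en-1-yl]-3-methylpenta-2,4-dien-1-yl]-4-(hydroxymethyl)-7-oxabicyclo[4.1.0]hept-3-ene-2,5-diol | CC1=CC[C@@H](O)C(C)(C)[C@H]1/C=C/C(C)=C\[C@H](O)[C@]12O[C@H]1[C@H](O)C(CO)=C[C@@H]2O | target

**Count**

Total step count: 19.
Longest linear sequence: 10 steps (steps 1–8, 18, 19; the ring A arm, steps 9–14, 16–19, is equally long).

**Steps most likely to fail**

Step 4 (Proposed new method). What may go wrong: chain growth to oligomers instead of ring closure; addition of the first alkoxide to the cis aldehyde, giving a lactol that dehydrates to a furan; weak catalyst control, giving much meso trans-diol. The fallback sets out from 4 and returns at 8, and makes the two ring bonds one after the other by known reactions. Alcohol 4 is protected with 4-methoxybenzyl trichloroacetimidate (cat. pyridinium p-toluenesulfonate, CH2Cl2) to give tert-butyl({(2Z)-2-iodo-4-[(4-methoxybenzyl)oxy]but-2-en-1-yl}oxy)dimethylsilane F1. Iodine–lithium exchange (t-BuLi, Et2O, −78 °C) and DMF give (2Z)-2-[(TBSO)methyl]-4-[(4-methoxybenzyl)oxy]but-2-enal F2. Zinc-mediated asymmetric alkynylation of F2 with tert-butyldimethyl(prop-2-yn-1-yloxy)silane (Zn(CH3)2, ProPhenol ligand, Ph3PO, toluene) sets the first carbinol in (2Z,4S)-7-(TBSO)-3-[(TBSO)methyl]-1-[(4-methoxybenzyl)oxy]hept-2-en-5-yn-4-ol F3. Hydroxyl-directed trans-hydroalumination and iodination (NaAlH2(OCH2CH2OCH3)2, THF; I2), as in step 2, give (2Z,4S,5Z)-7-(TBSO)-3-[(TBSO)methyl]-6-iodo-1-[(4-methoxybenzyl)oxy]hepta-2,5-dien-4-ol F4. Silylation (TBSOTf, 2,6-lutidine) gives the 4-O-TBS ether of F4, (2Z,4S,5Z)-4,7-bis(TBSO)-3-[(TBSO)methyl]-6-iodo-1-[(4-methoxybenzyl)oxy]hepta-2,5-diene F5, which rules out lactol formation. DDQ (CH2Cl2, pH 7 buffer) frees (2Z,4S,5Z)-4,7-bis(TBSO)-3-[(TBSO)methyl]-6-iodohepta-2,5-dien-1-ol F6, and MnO2 gives (2Z,4S,5Z)-4,7-bis(TBSO)-3-[(TBSO)methyl]-6-iodohepta-2,5-dienal F7. Intramolecular Nozaki–Hiyama–Kishi cyclization (CrCl2, catalytic NiCl2, DMF; with L* if cis selectivity needs support) closes the ring to (1S,4S)-4-(TBSO)-2,5-bis[(TBSO)methyl]cyclohexa-2,5-dien-1-ol F8, and TBSOTf with 2,6-lutidine then gives 8.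

Step 18. What may go wrong: poor facial selectivity at the aldehyde, because the catalyst has to work against the Felkin–Anh preference of the epoxy aldehyde (entry anti to the C1–O7 bond, on the side of the oxirane CH), which is expected to favour the C1' epimer. The fallback sets out from 11 and 25 and returns at 26; it turns the same substrate preference to advantage by making hydride the nucleophile. The two fragments are coupled under achiral conditions (CrCl2, catalytic NiCl2, DMSO, rt) to give the carbinol as an epimer mixture rich in the (1R)-epimer of 26, F9. The mixture is oxidized with Dess–Martin periodinane (NaHCO3, CH2Cl2) to the single dienone (2Z,4E)-1-[(1S,2S,5R,6S)-2,5-bis(TBSO)-4-[(TBSO)methyl]-7-oxabicyclo[4.1.0]hept-3-en-1-yl]-3-methyl-5-[(1S,5R)-5-(TBSO)-2,6,6-trimethylcyclohex-2-en-1-yl]penta-2,4-dien-1-one F10. Reduction of F10 with LiBH(sec-C4H9)3 (THF, −78 °C) should follow the Felkin–Anh path, away from the C2 silyloxy group, and give 26; the beta,beta-disubstituted enone should be reduced 1,2.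

Step 7. What may go wrong: poor facial selectivity of oxygen delivery, or oxidation at the doubly allylic positions of the diene. The fallback sets out from 9 and returns at 11; it replaces the directed electrophilic epoxidation by a nucleophilic one. Alcohol 9 is oxidized with MnO2 (CH2Cl2) to (3S,6S)-3,6-bis(TBSO)-4-[(TBSO)methyl]cyclohexa-1,4-diene-1-carbaldehyde F11. Weitz–Scheffer epoxidation of F11 (H2O2, NaHCO3, MeOH/THF, 0 °C, or t-BuOOH with DBU) attacks only the electron-poor enal alkene; hydroperoxide should add to the beta carbon anti to the neighbouring silyloxy group and close to epoxy aldehyde 11 directly.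

**Further compounds**

F1 | step 4 | tert-butyl({(2Z)-2-iodo-4-[(4-methoxybenzyl)oxy]but-2-en-1-yl}oxy)dimethylsilane | COc1ccc(COC/C=C(\I)CO[Si](C)(C)C(C)(C)C)cc1
F2 | step 4 | (2Z)-2-[(TBSO)methyl]-4-[(4-methoxybenzyl)oxy]but-2-enal | COc1ccc(COC/C=C(\C=O)CO[Si](C)(C)C(C)(C)C)cc1
F3 | step 4 | (2Z,4S)-7-(TBSO)-3-[(TBSO)methyl]-1-[(4-methoxybenzyl)oxy]hept-2-en-5-yn-4-ol | COc1ccc(COC/C=C(/CO[Si](C)(C)C(C)(C)C)[C@@H](O)C#CCO[Si](C)(C)C(C)(C)C)cc1
F4 | step 4 | (2Z,4S,5Z)-7-(TBSO)-3-[(TBSO)methyl]-6-iodo-1-[(4-methoxybenzyl)oxy]hepta-2,5-dien-4-ol | COc1ccc(COC/C=C(/CO[Si](C)(C)C(C)(C)C)[C@@H](O)/C=C(\I)CO[Si](C)(C)C(C)(C)C)cc1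
F5 | step 4 | (2Z,4S,5Z)-4,7-bis(TBSO)-3-[(TBSO)methyl]-6-iodo-1-[(4-methoxybenzyl)oxy]hepta-2,5-diene | COc1ccc(COC/C=C(/CO[Si](C)(C)C(C)(C)C)[C@@H](O[Si](C)(C)C(C)(C)C)/C=C(\I)CO[Si](C)(C)C(C)(C)C)cc1
F6 | step 4 | (2Z,4S,5Z)-4,7-bis(TBSO)-3-[(TBSO)methyl]-6-iodohepta-2,5-dien-1-ol | OC/C=C(/CO[Si](C)(C)C(C)(C)C)[C@@H](O[Si](C)(C)C(C)(C)C)/C=C(\I)CO[Si](C)(C)C(C)(C)C
F7 | step 4 | (2Z,4S,5Z)-4,7-bis(TBSO)-3-[(TBSO)methyl]-6-iodohepta-2,5-dienal | O=C/C=C(/CO[Si](C)(C)C(C)(C)C)[C@@H](O[Si](C)(C)C(C)(C)C)/C=C(\I)CO[Si](C)(C)C(C)(C)C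
F8 | step 4 | (1S,4S)-4-(TBSO)-2,5-bis[(TBSO)methyl]cyclohexa-2,5-dien-1-ol | CC(C)(C)[Si](C)(C)OCC1=C[C@H](O)C(CO[Si](C)(C)C(C)(C)C)=C[C@@H]1O[Si](C)(C)C(C)(C)C
F9 | step 18 | (1R,2Z,4E)-1-[(1S,2S,5R,6S)-2,5-bis(TBSO)-4-[(TBSO)methyl]-7-oxabicyclo[4.1.0]hept-3-en-1-yl]-3-methyl-5-[(1S,5R)-5-(TBSO)-2,6,6-trimethylcyclohex-2-en-1-yl]penta-2,4-dien-1-ol | CC1=CC[C@@H](O[Si](C)(C)C(C)(C)C)C(C)(C)[C@H]1/C=C/C(C)=C\[C@@H](O)[C@]12O[C@H]1[C@H](O[Si](C)(C)C(C)(C)C)C(CO[Si](C)(C)C(C)(C)C)=C[C@@H]2O[Si](C)(C)C(C)(C)C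
F10 | step 18 | (2Z,4E)-1-[(1S,2S,5R,6S)-2,5-bis(TBSO)-4-[(TBSO)methyl]-7-oxabicyclo[4.1.0]hept-3-en-1-yl]-3-methyl-5-[(1S,5R)-5-(TBSO)-2,6,6-trimethylcyclohex-2-en-1-yl]penta-2,4-dien-1-one | CC1=CC[C@@H](O[Si](C)(C)C(C)(C)C)C(C)(C)[C@H]1/C=C/C(C)=C\C(=O)[C@]12O[C@H]1[C@H](O[Si](C)(C)C(C)(C)C)C(CO[Si](C)(C)C(C)(C)C)=C[C@@H]2O[Si](C)(C)C(C)(C)C
F11 | step 7 | (3S,6S)-3,6-bis(TBSO)-4-[(TBSO)methyl]cyclohexa-1,4-diene-1-carbaldehyde | O=CC1=C[C@H](O[Si](C)(C)C(C)(C)C)C(CO[Si](C)(C)C(C)(C)C)=C[C@@H]1O[Si](C)(C)C(C)(C)C
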